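**Retrosynthetic overview**

1. The benzofuran is cut last, at O1–C2 and C3–C3a: Sonogashira coupling and 5-endo-dig closure of alkynol 26 with 5-iodo-2,4-dihydroxyacetophenone 28.
2. Alkyne 26 comes from lactol 24 of the cis-3-methyl-5-aryl γ-lactone 23. The C3 methine is set on lactone 17 by α-methylenation and 1,4-reduction, with protonation anti to the aryl group.
3. The strategy rests on the tertiary benzylic carbinol carbon (chain C4, bearing OH, CH3, CH2 and chromene C6). Its acid-labile C–O bond is made by inserting O into the C1–C2 bond of (S)-2-aryl-2-methylcyclobutanone 15, so the all-carbon quaternary centre becomes the γ-carbon of oxolan-2-one 17 with retention.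
4. Cyclobutanone 15 arises by enantioselective protio-semipinacol ring expansion of 1-(1-arylvinyl)cyclopropanol 13, made from ketone 5 (Shapiro reaction) and cyclopropanone hemiketal 8.
5. Rings form in the order: pyran ring of the chromene (step 2), cyclobutanone (step 6), oxolanone (step 7, opened again in steps 10 and 11), furan ring of the benzofuran (step 13).

Key step: step 7

Assumption: the sense of induction of the chiral acid in step 6 cannot be predicted with certainty; the (R)-catalyst is written, and its antipode is to be used if the first run shows that it leads to the (R)-ketone.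

**Route**

Step 1
Reactants: 1 1-(4-hydroxy-2-methoxyphenyl)ethanone; 2 3-chloro-3-methylbut-1-yne
Product: 3 1-[2-methoxy-4-(2-methylbut-3-yn-2-yloxy)phenyl]ethanone
Conditions: DBU, CuCl2·2H2O (0.1 mol%), MeCN, 0 °C
Reagents that add atoms: none
Why: Copper-catalysed O-propargylation of the acidic para-acyl phenol with the tertiary propargylic chloride (an SN1-type etherification) is the standard entry to aryl 1,1-dimethylpropargyl ethers and leaves the ketone untouched.

Step 2
Reactants: 3 1-[2-methoxy-4-(2-methylbut-3-yn-2-yloxy)phenyl]ethanone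
Product: 5 1-(7-methoxy-2,2-dimethyl-2H-chromen-6-yl)ethanone (encecalin), via ortho-allenylphenol 4 (not isolated)
Conditions: PhNEt2, 180 °C
Reagents that add atoms: none
Why: Aromatic propargyl Claisen rearrangement gives 4, which closes the pyran ring by 1,5-hydrogen shift and oxa-6π electrocyclisation; the [3,3] shift should go to C5 (para to OMe, flanked by H) and not to C3, which lies between the two oxygen substituents and is shielded by the methoxy methyl group turned away from the acetyl group.

Step 3
Reactants: 5 1-(7-methoxy-2,2-dimethyl-2H-chromen-6-yl)ethanone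
Product: 6 (E)-N'-[1-(7-methoxy-2,2-dimethyl-2H-chromen-6-yl)ethylidene]-2,4,6-tri(propan-2-yl)benzenesulfonohydrazide
Conditions: 2,4,6-(i-Pr)3C6H2SO2NHNH2, cat. HCl, MeOH/THF, rt
Reagents that add atoms: 2,4,6-tri(propan-2-yl)benzenesulfonohydrazide, CC(C)c1cc(C(C)C)c(S(=O)(=O)NN)c(C(C)C)c1
Why: Acid-catalysed condensation of the ketone with the sulfonyl hydrazide gives the arenesulfonylhydrazone needed for a Shapiro reaction, under conditions mild enough for the chromene.

Step 4
Reactants: 7 (1-ethoxycyclopropoxy)trimethylsilane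
Product: 8 1-ethoxycyclopropan-1-ol
Conditions: MeOH, rt; evaporation
Reagents that add atoms: none
Why: Methanolysis of the trimethylsilyl ether (silyl transfer to methanol) frees the cyclopropanone ethyl hemiketal without opening the three-membered ring.

Step 5
Reactants: 6 (E)-N'-[1-(7-methoxy-2,2-dimethyl-2H-chromen-6-yl)ethylidene]-2,4,6-tri(propan-2-yl)benzenesulfonohydrazide; 8 1-ethoxycyclopropan-1-ol
Product: 13 1-[1-(7-methoxy-2,2-dimethyl-2H-chromen-6-yl)ethenyl]cyclopropan-1-ol, via alkenyllithium 9 (not isolated), via alkenylmagnesium bromide 10 (not isolated), via hemiketal bromomagnesium salt 11 (not isolated), via cyclopropanone 12 (not isolated)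
Conditions: 6: n-BuLi (2.1 equiv), THF, −78 → 0 °C, then MgBr2·OEt2; 8: MeMgBr (1 equiv), THF, 0 °C; combine, 0 → 45 °C; aq. NH4Cl
Reagents that add atoms: none
Why: The Shapiro reaction of the trisylhydrazone (dianion formation at the methyl group, loss of sulfinate and N2) gives the 1-arylvinyl anion, which after transmetalation adds as a Grignard reagent to cyclopropanone released from its hemiketal magnesium salt, the established route to 1-alkenylcyclopropanols.

Step 6
Reactants: 13 1-[1-(7-methoxy-2,2-dimethyl-2H-chromen-6-yl)ethenyl]cyclopropan-1-ol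
Product: 15 (2S)-2-(7-methoxy-2,2-dimethyl-2H-chromen-6-yl)-2-methylcyclobutan-1-one, via benzylic cation 14 (not isolated)
Conditions: (R)-3,3'-bis(2,4,6-triisopropylphenyl)-1,1'-binaphthyl-2,2'-diyl N-triflylphosphoramide (5 mol%), toluene, 4 Å MS, −40 °C
Reagents that add atoms: none
Why: In this enantioselective protio-semipinacol rearrangement the chiral acid protonates the terminal CH2 of the electron-rich 1,1-disubstituted alkene, and within the ion pair of cation 14 and the chiral phosphoramide anion a cyclopropane CH2 migrates to one face of the benzylic carbon, so the counter-anion sets the quaternary (S) centre while the less basic chromene alkene stays unprotonated.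

Step 7
Reactants: 15 (2S)-2-(7-methoxy-2,2-dimethyl-2H-chromen-6-yl)-2-methylcyclobutan-1-one
Product: 17 (5S)-5-(7-methoxy-2,2-dimethyl-2H-chromen-6-yl)-5-methyloxolan-2-one, via peroxy hemiketal 16 (not isolated)
Conditions: 30% aq. H2O2 (3 equiv), 1 M aq. NaOH, THF/MeOH, 0 °C; aq. Na2SO3; NaH2PO4 buffer to pH 5–6, rt
Reagents that add atoms: hydrogen peroxide, OO
Why: Hydroperoxide anion adds to the strained carbonyl C1 of 15 to give the tetrahedral peroxy hemiketal 16, and the quaternary benzylic carbon C2 then shifts from C1 to the proximal peroxide oxygen, antiperiplanar to the breaking O–O bond, as hydroxide leaves. The closest known reaction type is the Baeyer–Villiger oxidation of 2,2-disubstituted cyclobutanones to γ-butyrolactones with basic hydrogen peroxide. The oxolan-2-one ring is closed not by cyclisation of a chain but by this 1,2-shift, a one-atom ring enlargement that inserts O into the C1–C2 bond (four-membered to five-membered ring, one new C–O bond). The carbinol stereocentre is controlled by the quaternary centre already present in 15, because the migrating carbon keeps its configuration, so (S)-15 should give (S)-17. The step needs migration of the quaternary carbon instead of the ring CH2 and no attack on the chromene C3=C4 bond; the first follows from the higher migratory aptitude of the tertiary carbon bearing the electron-rich 2-methoxy-4-alkoxyphenyl group, the second from a nucleophilic oxidant that a strained ketone accepts but an electron-rich alkene does not. Any hydroxy carboxylate formed by saponification should re-close to the lactone at pH 5–6, which is mild enough for the acid-labile benzylic C–O bond.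

Step 8
Reactants: 17 (5S)-5-(7-methoxy-2,2-dimethyl-2H-chromen-6-yl)-5-methyloxolan-2-one
Product: 21 (5S)-5-(7-methoxy-2,2-dimethyl-2H-chromen-6-yl)-5-methyl-3-methylideneoxolan-2-one, via lithium enolate 18 (not isolated), via Mannich base 19 (not isolated), via trimethylammonium iodide 20 (not isolated)
Conditions: LiN(i-Pr)2, THF, −78 °C; CH2=NMe2+ I−, −78 °C → rt; MeI, MeOH, rt; aq. NaHCO3/CH2Cl2, rt
Reagents that add atoms: N,N-dimethylmethaniminium iodide (CH2=NMe2+ I−), C=[N+](C)C.[I-]
Why: Mannich reaction of the lactone enolate with the preformed iminium salt, N-quaternisation and base-induced β-elimination of trimethylamine is the classical α-methylenation of γ-butyrolactones, and the non-enolisable quaternary C5 is unaffected.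

Step 9
Reactants: 21 (5S)-5-(7-methoxy-2,2-dimethyl-2H-chromen-6-yl)-5-methyl-3-methylideneoxolan-2-one
Product: 23 (3S,5S)-5-(7-methoxy-2,2-dimethyl-2H-chromen-6-yl)-3,5-dimethyloxolan-2-one, via lithium enolate 22 (not isolated)
Conditions: LiBH(s-Bu)3 (1.1 equiv), THF, −78 °C (21 added slowly to the hydride); MeOH, −78 °C; pH 7 buffer
Reagents that add atoms: none
Why: Conjugate (1,4) hydride reduction of the exocyclic enoate gives enolate 22, and kinetic protonation at C3 should occur on the ring face that carries the small C5 methyl group, anti to the bulky ortho-methoxyaryl group, so the new C3 methyl ends cis to the aryl group (3S).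

Step 10
Reactants: 23 (3S,5S)-5-(7-methoxy-2,2-dimethyl-2H-chromen-6-yl)-3,5-dimethyloxolan-2-one
Product: 24 (3S,5S)-5-(7-methoxy-2,2-dimethyl-2H-chromen-6-yl)-3,5-dimethyloxolan-2-ol (anomer mixture)
Conditions: i-Bu2AlH (1.1 equiv), CH2Cl2, −78 °C; aq. KNaC4H4O6
Reagents that add atoms: none
Why: Partial reduction of a γ-lactone with i-Bu2AlH at low temperature stops at the hemiacetal oxidation level and gives the lactol (C2 uncontrolled and destroyed in the next step) after a neutral work-up that spares the benzylic C–O bond.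

Step 11
Reactants: 24 (3S,5S)-5-(7-methoxy-2,2-dimethyl-2H-chromen-6-yl)-3,5-dimethyloxolan-2-ol
Product: 26 (2S,4S)-2-(7-methoxy-2,2-dimethyl-2H-chromen-6-yl)-4-methylhex-5-yn-2-ol, via hydroxy aldehyde 25 (not isolated)
Conditions: MeC(O)C(N2)P(O)(OMe)2 (2.5 equiv), K2CO3, MeOH, 0 °C → rt
Reagents that add atoms: dimethyl (1-diazo-2-oxopropyl)phosphonate, COP(=O)(OC)C(=[N+]=[N-])C(C)=O
Why: The Ohira–Bestmann variant of the Seyferth–Gilbert homologation acts on the ring-opened tautomer 25 (methanolysis of the reagent, Horner–Wadsworth–Emmons-type olefination, loss of N2 and 1,2-hydrogen shift) and gives the terminal alkyne under mild carbonate conditions that are expected to leave the adjacent methine and the free tertiary alcohol unchanged.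

Step 12
Reactants: 27 1-(2,4-dihydroxyphenyl)ethanone (2,4-dihydroxyacetophenone)
Product: 28 1-(2,4-dihydroxy-5-iodophenyl)ethanone
Conditions: BnMe3N[ICl2] (1 equiv), NaHCO3, CH2Cl2/MeOH, rt
Reagents that add atoms: benzyltrimethylammonium dichloroiodate, C[N+](C)(C)Cc1ccccc1.Cl[I-]Cl
Why: Electrophilic aromatic iodination of the resorcinol ring should take place at C5, ortho to the free 4-OH and para to the chelated 2-OH, because C3 between the two hydroxyl groups is the more hindered site for the bulky iodinating species.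

Step 13
Reactants: 26 (2S,4S)-2-(7-methoxy-2,2-dimethyl-2H-chromen-6-yl)-4-methylhex-5-yn-2-ol; 28 1-(2,4-dihydroxy-5-iodophenyl)ethanone
Product: 30 1-{6-hydroxy-2-[(2S,4S)-4-hydroxy-4-(7-methoxy-2,2-dimethyl-2H-chromen-6-yl)pentan-2-yl]-1-benzofuran-5-yl}ethanone (CNP0233723.1), via alkynylphenol 29 (not isolated)
Conditions: PdCl2(PPh3)2 (5 mol%), CuI (10 mol%), Et3N, DMF, 60 °C, Ar
Reagents that add atoms: none
Why: Sonogashira coupling of the terminal alkyne with the ortho-iodophenol is followed in the same pot by 5-endo-dig cycloisomerisation of 29 (attack of the 4-OH on the metal-activated alkyne) to build the benzofuran, while the hydrogen-bonded 2-OH, the tertiary alcohol and both stereocentres lie outside the reacting atoms.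

**Compound list**

1 | 1-(4-hydroxy-2-methoxyphenyl)ethanone | CC(=O)c1ccc(O)cc1OC | starting material
2 | 3-chloro-3-methylbut-1-yne | C#CC(C)(C)Cl | starting material
3 | 1-[2-methoxy-4-(2-methylbut-3-yn-2-yloxy)phenyl]ethanone | CC(=O)c1ccc(OC(C)(C)C#C)cc1OC | intermediate
4 | 1-[4-hydroxy-2-methoxy-5-(3-methylbuta-1,2-dien-1-yl)phenyl]ethanone | CC(=O)c1cc(C=C=C(C)C)c(O)cc1OC | intermediate
5 | 1-(7-methoxy-2,2-dimethyl-2H-chromen-6-yl)ethanone | COc1cc2c(cc1C(C)=O)C=CC(C)(C)O2 | intermediate
6 | (E)-N'-[1-(7-methoxy-2,2-dimethyl-2H-chromen-6-yl)ethylidene]-2,4,6-tri(propan-2-yl)benzenesulfonohydrazide | COc1cc2c(cc1/C(C)=N/NS(=O)(=O)c1c(C(C)C)cc(C(C)C)cc1C(C)C)C=CC(C)(C)O2 | intermediate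
7 | (1-ethoxycyclopropoxy)trimethylsilane | CCOC1(CC1)O[Si](C)(C)C | starting material
8 | 1-ethoxycyclopropan-1-ol | CCOC1(O)CC1 | intermediate
9 | [1-(7-methoxy-2,2-dimethyl-2H-chromen-6-yl)ethenyl]lithium | COc1cc2c(cc1C(=C)[Li])C=CC(C)(C)O2 | intermediate
10 | [1-(7-methoxy-2,2-dimethyl-2H-chromen-6-yl)ethenyl]magnesium bromide | COc1cc2c(cc1C(=C)[Mg]Br)C=CC(C)(C)O2 | intermediate
11 | bromomagnesium 1-ethoxycyclopropan-1-olate | CCOC1(CC1)O[Mg]Br | intermediate
12 | cyclopropanone | O=C1CC1 | intermediate
13 | 1-[1-(7-methoxy-2,2-dimethyl-2H-chromen-6-yl)ethenyl]cyclopropan-1-ol | COc1cc2c(cc1C(=C)C1(O)CC1)C=CC(C)(C)O2 | intermediate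
14 | 1-(1-hydroxycyclopropyl)-1-(7-methoxy-2,2-dimethyl-2H-chromen-6-yl)ethylium (paired with the chiral phosphoramide anion) | COc1cc2c(cc1[C+](C)C1(O)CC1)C=CC(C)(C)O2 | intermediate
15 | (2S)-2-(7-methoxy-2,2-dimethyl-2H-chromen-6-yl)-2-methylcyclobutan-1-one | COc1cc2c(cc1[C@]3(C)CCC3=O)C=CC(C)(C)O2 | intermediate
16 | (2S)-1-hydroperoxy-2-(7-methoxy-2,2-dimethyl-2H-chromen-6-yl)-2-methylcyclobutan-1-ol | COc1cc2c(cc1[C@]3(C)CCC3(O)OO)C=CC(C)(C)O2 | intermediate
17 | (5S)-5-(7-methoxy-2,2-dimethyl-2H-chromen-6-yl)-5-methyloxolan-2-one | COc1cc2c(cc1[C@]3(C)CCC(=O)O3)C=CC(C)(C)O2 | intermediate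
18 | lithium (5S)-5-(7-methoxy-2,2-dimethyl-2H-chromen-6-yl)-5-methyl-4,5-dihydrofuran-2-olate | COc1cc2c(cc1[C@]3(C)CC=C(O[Li])O3)C=CC(C)(C)O2 | intermediate
19 | (5S)-3-[(dimethylamino)methyl]-5-(7-methoxy-2,2-dimethyl-2H-chromen-6-yl)-5-methyloxolan-2-one (C3 epimers) | COc1cc2c(cc1[C@]3(C)CC(CN(C)C)C(=O)O3)C=CC(C)(C)O2 | intermediate
20 | {[(5S)-5-(7-methoxy-2,2-dimethyl-2H-chromen-6-yl)-5-methyl-2-oxooxolan-3-yl]methyl}trimethylammonium iodide | COc1cc2c(cc1[C@]3(C)CC(C[N+](C)(C)C)C(=O)O3)C=CC(C)(C)O2.[I-] | intermediate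
21 | (5S)-5-(7-methoxy-2,2-dimethyl-2H-chromen-6-yl)-5-methyl-3-methylideneoxolan-2-one | COc1cc2c(cc1[C@]3(C)CC(=C)C(=O)O3)C=CC(C)(C)O2 | intermediate
22 | lithium (5S)-5-(7-methoxy-2,2-dimethyl-2H-chromen-6-yl)-3,5-dimethyl-4,5-dihydrofuran-2-olate | COc1cc2c(cc1[C@]3(C)CC(C)=C(O[Li])O3)C=CC(C)(C)O2 | intermediate
23 | (3S,5S)-5-(7-methoxy-2,2-dimethyl-2H-chromen-6-yl)-3,5-dimethyloxolan-2-one | COc1cc2c(cc1[C@]3(C)C[C@H](C)C(=O)O3)C=CC(C)(C)O2 | intermediate
24 | (3S,5S)-5-(7-methoxy-2,2-dimethyl-2H-chromen-6-yl)-3,5-dimethyloxolan-2-ol (anomer mixture) | COc1cc2c(cc1[C@]3(C)C[C@H](C)C(O)O3)C=CC(C)(C)O2 | intermediate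
25 | (2S,4S)-4-hydroxy-4-(7-methoxy-2,2-dimethyl-2H-chromen-6-yl)-2-methylpentanal | COc1cc2c(cc1[C@@](C)(O)C[C@H](C)C=O)C=CC(C)(C)O2 | intermediate
26 | (2S,4S)-2-(7-methoxy-2,2-dimethyl-2H-chromen-6-yl)-4-methylhex-5-yn-2-ol | COc1cc2c(cc1[C@@](C)(O)C[C@H](C)C#C)C=CC(C)(C)O2 | intermediate
27 | 1-(2,4-dihydroxyphenyl)ethanone | CC(=O)c1ccc(O)cc1O | starting material
28 | 1-(2,4-dihydroxy-5-iodophenyl)ethanone | CC(=O)c1cc(I)c(O)cc1O | intermediate
29 | 1-{2,4-dihydroxy-5-[(3S,5S)-5-hydroxy-5-(7-methoxy-2,2-dimethyl-2H-chromen-6-yl)-3-methylhex-1-yn-1-yl]phenyl}ethanone | COc1cc2c(cc1[C@@](C)(O)C[C@H](C)C#Cc1cc(C(C)=O)c(O)cc1O)C=CC(C)(C)O2 | intermediate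
30 | 1-{6-hydroxy-2-[(2S,4S)-4-hydroxy-4-(7-methoxy-2,2-dimethyl-2H-chromen-6-yl)pentan-2-yl]-1-benzofuran-5-yl}ethanone | COc1cc2c(cc1[C@@](C)(O)C[C@H](C)c1cc3cc(C(C)=O)c(O)cc3o1)C=CC(C)(C)O2 | target

**Step count and risks**

Total step count: 13. Longest linear sequence: 11 steps (1, 2, 3, 5, 6, 7, 8, 9, 10, 11, 13); steps 4 and 12 prepare the two side components.

Steps most likely to fail:

1. Step 6. The cation is stabilised by two oxygen donors and may separate from the chiral anion before the ring expansion, which would erode enantiofacial control; slow acid-induced oligomerisation through the chromene alkene may compete. Fallback: setting out from 13, the rearrangement is run with the achiral acid (PhO)2P(O)OH (10 mol%, toluene, 0 °C) to give racemic 2-(7-methoxy-2,2-dimethyl-2H-chromen-6-yl)-2-methylcyclobutan-1-one F1. Its enantiomers are then separated by preparative supercritical-fluid chromatography on cellulose tris(3,5-dimethylphenylcarbamate), and the (S)-enantiomer is 15, where the route is rejoined.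

2. Step 9. Protonation of enolate 22 may discriminate poorly between the two ring faces, since the controlling groups sit at the remote C5, and 22 may add in Michael fashion to unreduced 21. Fallback: setting out from 21, the reduction is run without regard to selectivity (NaBH4, MeOH, 0 °C) and 23 is separated by chromatography from its C3 epimer (3R,5S)-5-(7-methoxy-2,2-dimethyl-2H-chromen-6-yl)-3,5-dimethyloxolan-2-one F2. The epimer is re-equilibrated under thermodynamic control (DBU, toluene, 60 °C), where the isomer with 3-methyl cis to 5-aryl is expected to be favoured, and recycled; the route is rejoined at 23.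

3. Step 5. Generation of the alkenyl anion may be incomplete (competing ring lithiation next to the methoxy group, premature protonation), and cyclopropanone may oligomerise before it is captured. Fallback: setting out from 5, condensation with N2H4·H2O (Et3N, EtOH, reflux) gives [1-(7-methoxy-2,2-dimethyl-2H-chromen-6-yl)ethylidene]hydrazine F3. Barton vinyl iodide synthesis (I2, 1,1,3,3-tetramethylguanidine, THF, 0 °C) then gives 6-(1-iodoethenyl)-7-methoxy-2,2-dimethyl-2H-chromene F4, a storable precursor. Iodine–lithium exchange (t-BuLi, 2 equiv, Et2O, −78 °C) delivers alkenyllithium 9 cleanly, which is carried on as in step 5 (MgBr2·OEt2, then 11/12) to rejoin the route at 13.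

**Further compounds**

F1 | step 6 | racemic 2-(7-methoxy-2,2-dimethyl-2H-chromen-6-yl)-2-methylcyclobutan-1-one | COc1cc2c(cc1C3(C)CCC3=O)C=CC(C)(C)O2
F2 | step 9 | (3R,5S)-5-(7-methoxy-2,2-dimethyl-2H-chromen-6-yl)-3,5-dimethyloxolan-2-one | COc1cc2c(cc1[C@]3(C)C[C@@H](C)C(=O)O3)C=CC(C)(C)O2
F3 | step 5 | [1-(7-methoxy-2,2-dimethyl-2H-chromen-6-yl)ethylidene]hydrazine | COc1cc2c(cc1C(C)=NN)C=CC(C)(C)O2
F4 | step 5 | 6-(1-iodoethenyl)-7-methoxy-2,2-dimethyl-2H-chromene | COc1cc2c(cc1C(=C)I)C=CC(C)(C)O2
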